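The ten-membered carbocycle C1–C10 is opened at C1–C2, the aldol bond between the C1 carbinol and the C3 ketone. The feature exploited is the fully substituted, oxygenated C10 next to C1: the C1 aldehyde cannot enolise and can chelate magnesium through O10, while the Z-C4=C5 alkene and the cis-fused lactone (O–C12–C11–C7–C6) bend the chain. One chelation-controlled Mukaiyama aldol should therefore form C1–C2, close the carbocycle and set C1. Its precursor is a seco 2-silyloxy-1,3-diene (C2–C5) aldehyde already carrying the α-methylene lactone, the C8 angelate and the C10 PMB ether, assembled from (S)-linalool, methyl acrylate, a Z-iodoenal and angelic acid.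

Key step: step 16

Remark: locants are those of germacranolides (carbocycle C1–C10, lactone oxygen on C6, C12 carbonyl, C13 methylene, C14 methyl on C10, C15 methyl on C4); CIP descriptors change along the route where substituent priorities change (iodine, silicon), the spatial arrangement staying that of the target.

Step 1
Reactants: 1 (S)-(+)-linalool
Product: 2 (3S)-3-[(4-methoxyphenyl)methoxy]-3,7-dimethylocta-1,6-diene
Conditions: NaH, PMBCl, Bu4NI (cat.), THF/DMF, 0 → 50 °C
Reagents that add atoms: 4-methoxybenzyl chloride, COc1ccc(CCl)cc1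
Why: Williamson etherification of the tertiary alkoxide with the reactive benzylic chloride (iodide catalysis) should install the chelating, oxidatively removable O10 group at the outset, with the C10 stereocentre taken unchanged from the chiral pool.

Step 2
Reactants: 2 linalyl PMB ether
Product: 3 (4S)-4-[(4-methoxyphenyl)methoxy]-4-methylhex-5-enal
Conditions: O3 (1 equiv, Sudan Red 7B end point), pyridine, CH2Cl2, −78 °C
Reagents that add atoms: ozone, [O-][O+]=O
Why: Chemoselective ozonolysis (pyridine-mediated, so no separate reduction) should cleave the electron-rich trisubstituted alkene well before the hindered, inductively deactivated vinyl group and give the C7 aldehyde.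

Step 3
Reactants: 3 aldehyde
Product: 6 (2R,4S)-4-[(4-methoxyphenyl)methoxy]-4-methylhex-5-ene-1,2-diol, via anilinooxy aldehyde 4 (not isolated), via anilinooxy alcohol 5 (not isolated)
Conditions: PhNO (slow addition), L-proline (20 mol %), MeCN, −20 °C; then NaBH4, EtOH, 0 °C; then Zn, AcOH, rt
Reagents that add atoms: nitrosobenzene, O=Nc1ccccc1
Why: Proline-catalysed α-aminoxylation through the E-enamine, in which the carboxylic acid delivers the nitroso oxygen to one enamine face, should set C8 as R under catalyst control (L-proline), and borohydride reduction followed by reductive N–O cleavage should give the diol.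

Step 4
Reactants: 6 diol
Product: 7 (2R,4S)-4-[(4-methoxyphenyl)methoxy]-4-methyl-1,2-bis(triethylsilyloxy)hex-5-ene
Conditions: TESCl, imidazole, DMF, 0 °C → rt
Reagents that add atoms: chlorotriethylsilane, CC[Si](Cl)(CC)CC
Why: Imidazole-promoted silylation should protect both hydroxyls, the primary silyl ether being the one that the following oxidation consumes.

Step 5
Reactants: 7 bis-silyl ether
Product: 9 (2R,4S)-4-[(4-methoxyphenyl)methoxy]-4-methyl-2-(triethylsilyloxy)hex-5-enal, via alkoxysulfonium chloride 8 (not isolated)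
Conditions: (COCl)2, DMSO, CH2Cl2, −78 → −30 °C; then Et3N, −78 → 0 °C
Reagents that add atoms: none
Why: Under Swern conditions a primary triethylsilyl ether is cleaved by the chlorosulfonium salt and oxidised in the same flask while the secondary one survives, which should give the α-silyloxy aldehyde with C8 intact and without a separate deprotection.

Step 6
Reactants: 9 α-silyloxy aldehyde; 10 methyl acrylate
Product: 11 methyl (4R,6S)-3-hydroxy-6-[(4-methoxyphenyl)methoxy]-6-methyl-2-methylidene-4-(triethylsilyloxy)oct-7-enoate (both C3 epimers)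
Conditions: DABCO (1 equiv), methyl acrylate (excess), MeOH, rt
Reagents that add atoms: none
Why: The Morita–Baylis–Hillman reaction, which is fast for an electron-poor α-oxygenated aldehyde and uses an amine too weakly basic to epimerise C8, should join the acrylate unit (C11–C13) to C7; the new carbinol centre forms unselectively and is erased in the next step.

Step 7
Reactants: 11 Baylis–Hillman adduct
Product: 12 methyl (2Z,4R,6S)-2-(bromomethyl)-6-[(4-methoxyphenyl)methoxy]-6-methyl-4-(triethylsilyloxy)octa-2,7-dienoate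
Conditions: NBS, Me2S, CH2Cl2, 0 °C → rt
Reagents that add atoms: N-bromosuccinimide, O=C1CCC(=O)N1Br
Why: Corey–Kim-type activation of the allylic alcohol as an alkoxysulfonium salt and SN2′ attack of bromide should give the transposed 2-(bromomethyl)enoate as the thermodynamically preferred Z isomer, the C7 carbinol centre becoming sp2.

Step 8
Reactants: 13 but-2-yn-1-ol
Product: 15 (2Z)-3-iodobut-2-en-1-ol, via alkenylalanate 14 (not isolated)
Conditions: NaAlH2(OCH2CH2OMe)2, THF, 0 °C → rt; then I2, −78 °C
Reagents that add atoms: iodine, II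
Why: Hydroxyl-directed trans-hydroalumination puts aluminium on the distal alkyne carbon in a five-membered alanate, and iodinolysis with retention should fix the Z geometry (iodine cis to the carbinol carbon) that later becomes the C4=C5 alkene.

Step 9
Reactants: 15 (2Z)-3-iodobut-2-en-1-ol
Product: 16 (2Z)-3-iodobut-2-enal
Conditions: MnO2, CH2Cl2, rt, dark; solution used at once
Reagents that add atoms: none
Why: Neutral allylic oxidation with MnO2 should give the enal without the Z/E isomerisation that acid or light would cause.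

Step 10
Reactants: 12 allylic bromide; 16 (2Z)-3-iodobut-2-enal
Product: 18 (4S,5R)-5-[(1Z)-2-iodoprop-1-en-1-yl]-4-[(1R,3S)-3-[(4-methoxyphenyl)methoxy]-3-methyl-1-(triethylsilyloxy)pent-4-en-1-yl]-3-methylideneoxolan-2-one, via hydroxy ester 17 (not isolated)
Conditions: In powder, THF/H2O (2:1), rt; then PPTS (cat.), toluene, 50 °C
Reagents that add atoms: none
Why: Indium-mediated Barbier allylation then lactonisation: the Z-allylindium should react through a six-membered chair with C8 axial, which gives the syn C6/C7 pair (cis-lactone), while 1,3-allylic strain keeps H8 in the alkene plane so that the aldehyde adds to C7 anti to the C9 chain with the non-chelating silyloxy group outside, setting C6 and C7 relative to C8 as in the target.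

Step 11
Reactants: 18 silyl-protected lactone
Product: 19 (4R,5R)-4-[(1R,3S)-1-hydroxy-3-[(4-methoxyphenyl)methoxy]-3-methylpent-4-en-1-yl]-5-[(1Z)-2-iodoprop-1-en-1-yl]-3-methylideneoxolan-2-one
Conditions: HF·pyridine, pyridine, THF, 0 °C
Reagents that add atoms: none
Why: Buffered HF·pyridine desilylation should free the C8 hydroxyl under non-basic conditions that neither open nor migrate the lactone and spare the acid-sensitive tertiary allylic ether.

Step 12
Reactants: 19 hydroxy lactone; 20 angelic acid
Product: 22 (1R,3S)-1-[(2R,3R)-2-[(1Z)-2-iodoprop-1-en-1-yl]-4-methylidene-5-oxooxolan-3-yl]-3-[(4-methoxyphenyl)methoxy]-3-methylpent-4-en-1-yl (2Z)-2-methylbut-2-enoate, via mixed anhydride 21 (not isolated)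
Conditions: 20, 2,4,6-Cl3C6H2COCl, Et3N, toluene, rt; then 19, 80 °C
Reagents that add atoms: none
Why: Esterification through the 2,4,6-trichlorobenzoyl mixed anhydride without a nucleophilic catalyst (Yamaguchi-type) should acylate the hindered C8 alcohol at the angeloyl carbonyl without Z-to-E isomerisation to the tiglate, and is placed before the base-sensitive Z-enone exists.

Step 13
Reactants: 22 vinyl iodide angelate; 23 tributyl(1-ethoxyvinyl)stannane
Product: 25 (1R,3S)-3-[(4-methoxyphenyl)methoxy]-3-methyl-1-[(2S,3R)-2-[(1Z)-2-methyl-3-oxobut-1-en-1-yl]-4-methylidene-5-oxooxolan-3-yl]pent-4-en-1-yl (2Z)-2-methylbut-2-enoate, via ethoxydiene 24 (not isolated)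
Conditions: Pd(PPh3)4 (5 mol %), CuI (20 mol %), DMF, rt; then 5% aq. citric acid, THF, rt
Reagents that add atoms: water, O
Why: Copper-assisted Stille coupling should replace iodine by the 1-ethoxyvinyl group with retention of the Z geometry at a temperature at which carbopalladation of the methylene lactone does not compete, and mild hydrolysis of the enol ether then releases the C3 methyl ketone only after O6 is locked in the lactone, so that no furan can form from a free Z-γ-hydroxy enone.

Step 14
Reactants: 25 methyl ketone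
Product: 26 (1R,3S)-3-[(4-methoxyphenyl)methoxy]-3-methyl-1-[(2S,3R)-2-[(1Z)-2-methyl-3-oxobut-1-en-1-yl]-4-methylidene-5-oxooxolan-3-yl]-4-oxobutyl (2Z)-2-methylbut-2-enoate
Conditions: O3 (Sudan Red 7B end point), pyridine, CH2Cl2, −78 °C
Reagents that add atoms: ozone, [O-][O+]=O
Why: Chemoselective ozonolysis: the vinyl group is the only alkene not conjugated with a carbonyl group and should be cleaved before the enone, the angelate and the methylene lactone, which unveils the non-enolisable C1 aldehyde only two steps before the ring closure.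

Step 15
Reactants: 26 keto aldehyde
Product: 27 (1R,3S)-3-[(4-methoxyphenyl)methoxy]-3-methyl-1-[(2S,3R)-2-[(1Z)-2-methyl-3-(triethylsilyloxy)buta-1,3-dien-1-yl]-4-methylidene-5-oxooxolan-3-yl]-4-oxobutyl (2Z)-2-methylbut-2-enoate
Conditions: TESOTf, Et3N, CH2Cl2, −78 °C; cold aq. NaHCO3 quench, Et3N-deactivated silica
Reagents that add atoms: triethylsilyl trifluoromethanesulfonate, CC[Si](CC)(CC)OS(=O)(=O)C(F)(F)F
Why: Soft enolisation (silyl triflate and amine) should silylate the more Lewis-basic enone oxygen and remove a C2 proton to give the cross-conjugated 2-silyloxy-1,3-diene, while the hindered aldehyde has no α-hydrogen and silyl triflates are poor promoters of aldol addition to aldehydes at −78 °C in the presence of amine; the triethylsilyl group is chosen because it is lost more readily than a bulkier one after the aldol step.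

Step 16
Reactants: 27 silyl dienol ether seco-aldehyde
Product: 28 10-O-(4-methoxybenzyl) ether of the target (1S,6S,7R,8R,10S)
Conditions: MgBr2·OEt2 (3 equiv), CH2Cl2, −20 → 0 °C, slow addition of 27 (final 1 mM)
Reagents that add atoms: none
Why: Proposed new method: MgBr2 should bind the C1 aldehyde oxygen and the C10 ether oxygen in a five-membered chelate, the C2 terminus of the silyl dienol ether adds to the activated carbonyl through an open transition state, and loss of silicon as Et3SiBr leaves a chelated magnesium aldolate that is protonated on aqueous work-up. The closest known reactions are the chelation-controlled Mukaiyama aldol additions of enol silanes to α-alkoxy aldehydes with MgBr2·OEt2 and intramolecular aldol closures of medium rings; a ten-membered closure of this kind has not been shown. The carbocycle closes in a 10-exo-trig mode with respect to the aldehyde (enol-endo for the nucleophile). C1 is controlled by the C10 stereocentre: in the chelate C2 attacks the face that carries the small C10 methyl, which places C2 roughly anti to C9 about the C10–C1 bond (a torsion the forming ring accommodates, whereas the other face would need a near-eclipsed arrangement) and should give the 1S carbinol syn to O10. The step needs ring closure over oligomerisation and attack at the aldehyde only; high dilution, the Z-C4=C5 alkene and the cis-lactone that fold C2 towards C1, the non-enolisable aldehyde, and a weak non-basic Lewis acid that spares the methylene lactone, the angelate and the PMB ether should secure this.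

Step 17
Reactants: 28 10-O-PMB ether
Product: 29 target (1S,4Z,6S,7R,8R,10S)-1,10-dihydroxy-3-oxogermacra-4,11(13)-dien-12,6-olid-8-yl (2Z)-2-methylbut-2-enoate
Conditions: DDQ (1.5 equiv), CH2Cl2/aq. KH2PO4–K2HPO4 buffer pH 7 (10:1), 0 °C
Reagents that add atoms: none
Why: Oxidative cleavage of the electron-rich benzyl ether (hydride abstraction by DDQ, hydrolysis of the oxocarbenium ion by the excess of water) should free the tertiary C10 alcohol under neutral conditions that spare the β-hydroxy ketone, the Z-enone, the methylene lactone and the angelate.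

Compound list
1 | (S)-(+)-linalool, (3S)-3,7-dimethylocta-1,6-dien-3-ol | C=C[C@@](C)(O)CCC=C(C)C | starting material
2 | (3S)-3-[(4-methoxyphenyl)methoxy]-3,7-dimethylocta-1,6-diene | C=C[C@@](C)(OCc1ccc(OC)cc1)CCC=C(C)C | intermediate
3 | (4S)-4-[(4-methoxyphenyl)methoxy]-4-methylhex-5-enal | C=C[C@@](C)(OCc1ccc(OC)cc1)CCC=O | intermediate
4 | (2R,4S)-2-(anilinooxy)-4-[(4-methoxyphenyl)methoxy]-4-methylhex-5-enal | O=C[C@H](ONc1ccccc1)C[C@](C)(OCc1ccc(OC)cc1)C=C | intermediate
5 | (2R,4S)-2-(anilinooxy)-4-[(4-methoxyphenyl)methoxy]-4-methylhex-5-en-1-ol | OC[C@H](ONc1ccccc1)C[C@](C)(OCc1ccc(OC)cc1)C=C | intermediate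
6 | (2R,4S)-4-[(4-methoxyphenyl)methoxy]-4-methylhex-5-ene-1,2-diol | OC[C@H](O)C[C@](C)(OCc1ccc(OC)cc1)C=C | intermediate
7 | (2R,4S)-4-[(4-methoxyphenyl)methoxy]-4-methyl-1,2-bis(triethylsilyloxy)hex-5-ene | CC[Si](CC)(CC)OC[C@H](O[Si](CC)(CC)CC)C[C@](C)(OCc1ccc(OC)cc1)C=C | intermediate
8 | {[(2R,4S)-4-[(4-methoxyphenyl)methoxy]-4-methyl-2-(triethylsilyloxy)hex-5-en-1-yl]oxy}dimethylsulfonium chloride | C[S+](C)OC[C@H](O[Si](CC)(CC)CC)C[C@](C)(OCc1ccc(OC)cc1)C=C.[Cl-] | intermediate
9 | (2R,4S)-4-[(4-methoxyphenyl)methoxy]-4-methyl-2-(triethylsilyloxy)hex-5-enal | O=C[C@H](O[Si](CC)(CC)CC)C[C@](C)(OCc1ccc(OC)cc1)C=C | intermediate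
10 | methyl acrylate | C=CC(=O)OC | starting material
11 | methyl (4R,6S)-3-hydroxy-6-[(4-methoxyphenyl)methoxy]-6-methyl-2-methylidene-4-(triethylsilyloxy)oct-7-enoate (both C3 epimers) | C=C(C(=O)OC)C(O)[C@H](O[Si](CC)(CC)CC)C[C@](C)(OCc1ccc(OC)cc1)C=C | intermediate
12 | methyl (2Z,4R,6S)-2-(bromomethyl)-6-[(4-methoxyphenyl)methoxy]-6-methyl-4-(triethylsilyloxy)octa-2,7-dienoate | COC(=O)/C(CBr)=C/[C@H](O[Si](CC)(CC)CC)C[C@](C)(OCc1ccc(OC)cc1)C=C | intermediate
13 | but-2-yn-1-ol | CC#CCO | starting material
14 | sodium 2,2-bis(2-methoxyethoxy)-3-methyl-2,5-dihydro-1,2-oxaaluminol-2-uide (cyclic alkenylalanate) | CC1=CCO[Al-]1(OCCOC)OCCOC.[Na+] | intermediate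
15 | (2Z)-3-iodobut-2-en-1-ol | C/C(I)=C/CO | intermediate
16 | (2Z)-3-iodobut-2-enal | C/C(I)=C/C=O | intermediate
17 | methyl (3S,4R,6S)-3-[(1R,2Z)-1-hydroxy-3-iodobut-2-en-1-yl]-6-[(4-methoxyphenyl)methoxy]-6-methyl-2-methylidene-4-(triethylsilyloxy)oct-7-enoate | C/C(I)=C/[C@H](O)[C@H](C(=C)C(=O)OC)[C@H](O[Si](CC)(CC)CC)C[C@](C)(OCc1ccc(OC)cc1)C=C | intermediate
18 | (4S,5R)-5-[(1Z)-2-iodoprop-1-en-1-yl]-4-[(1R,3S)-3-[(4-methoxyphenyl)methoxy]-3-methyl-1-(triethylsilyloxy)pent-4-en-1-yl]-3-methylideneoxolan-2-one (cis-lactone) | C/C(I)=C/[C@@H]1OC(=O)C(=C)[C@@H]1[C@H](O[Si](CC)(CC)CC)C[C@](C)(OCc2ccc(OC)cc2)C=C | intermediate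
19 | (4R,5R)-4-[(1R,3S)-1-hydroxy-3-[(4-methoxyphenyl)methoxy]-3-methylpent-4-en-1-yl]-5-[(1Z)-2-iodoprop-1-en-1-yl]-3-methylideneoxolan-2-one | C/C(I)=C/[C@@H]1OC(=O)C(=C)[C@@H]1[C@H](O)C[C@](C)(OCc2ccc(OC)cc2)C=C | intermediate
20 | angelic acid, (2Z)-2-methylbut-2-enoic acid | C/C=C(/C)C(=O)O | starting material
21 | (2Z)-2-methylbut-2-enoic 2,4,6-trichlorobenzoic anhydride | C/C=C(/C)C(=O)OC(=O)c1c(Cl)cc(Cl)cc1Cl | intermediate
22 | (1R,3S)-1-[(2R,3R)-2-[(1Z)-2-iodoprop-1-en-1-yl]-4-methylidene-5-oxooxolan-3-yl]-3-[(4-methoxyphenyl)methoxy]-3-methylpent-4-en-1-yl (2Z)-2-methylbut-2-enoate | C/C(I)=C/[C@@H]1OC(=O)C(=C)[C@@H]1[C@H](OC(=O)/C(C)=C\C)C[C@](C)(OCc2ccc(OC)cc2)C=C | intermediate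
23 | tributyl(1-ethoxyvinyl)stannane | CCCC[Sn](CCCC)(CCCC)C(=C)OCC | starting material
24 | (1R,3S)-1-[(2S,3R)-2-[(1Z)-3-ethoxy-2-methylbuta-1,3-dien-1-yl]-4-methylidene-5-oxooxolan-3-yl]-3-[(4-methoxyphenyl)methoxy]-3-methylpent-4-en-1-yl (2Z)-2-methylbut-2-enoate | C=C(OCC)/C(C)=C\[C@@H]1OC(=O)C(=C)[C@@H]1[C@H](OC(=O)/C(C)=C\C)C[C@](C)(OCc2ccc(OC)cc2)C=C | intermediate
25 | (1R,3S)-3-[(4-methoxyphenyl)methoxy]-3-methyl-1-[(2S,3R)-2-[(1Z)-2-methyl-3-oxobut-1-en-1-yl]-4-methylidene-5-oxooxolan-3-yl]pent-4-en-1-yl (2Z)-2-methylbut-2-enoate | CC(=O)/C(C)=C\[C@@H]1OC(=O)C(=C)[C@@H]1[C@H](OC(=O)/C(C)=C\C)C[C@](C)(OCc2ccc(OC)cc2)C=C | intermediate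
26 | (1R,3S)-3-[(4-methoxyphenyl)methoxy]-3-methyl-1-[(2S,3R)-2-[(1Z)-2-methyl-3-oxobut-1-en-1-yl]-4-methylidene-5-oxooxolan-3-yl]-4-oxobutyl (2Z)-2-methylbut-2-enoate | CC(=O)/C(C)=C\[C@@H]1OC(=O)C(=C)[C@@H]1[C@H](OC(=O)/C(C)=C\C)C[C@](C)(OCc2ccc(OC)cc2)C=O | intermediate
27 | (1R,3S)-3-[(4-methoxyphenyl)methoxy]-3-methyl-1-[(2S,3R)-2-[(1Z)-2-methyl-3-(triethylsilyloxy)buta-1,3-dien-1-yl]-4-methylidene-5-oxooxolan-3-yl]-4-oxobutyl (2Z)-2-methylbut-2-enoate (key-step precursor) | C=C(O[Si](CC)(CC)CC)/C(C)=C\[C@@H]1OC(=O)C(=C)[C@@H]1[C@H](OC(=O)/C(C)=C\C)C[C@](C)(OCc2ccc(OC)cc2)C=O | intermediate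
28 | (1S,4Z,6S,7R,8R,10S)-1-hydroxy-10-[(4-methoxyphenyl)methoxy]-3-oxogermacra-4,11(13)-dien-12,6-olid-8-yl (2Z)-2-methylbut-2-enoate (key-step product) | C=C1C(=O)O[C@H]2/C=C(/C)C(=O)C[C@H](O)[C@@](C)(OCc3ccc(OC)cc3)C[C@@H](OC(=O)/C(C)=C\C)[C@@H]12 | intermediate
29 | (1S,4Z,6S,7R,8R,10S)-1,10-dihydroxy-3-oxogermacra-4,11(13)-dien-12,6-olid-8-yl (2Z)-2-methylbut-2-enoate, CNP0271189.1 | C=C1C(=O)O[C@H]2/C=C(/C)C(=O)C[C@H](O)[C@@](C)(O)C[C@@H](OC(=O)/C(C)=C\C)[C@@H]12 | target

Total step count: 17 (steps 8 and 9 make the iodoenal branch). Longest linear sequence: 15 steps (1–7 and 10–17) from (S)-linalool.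

Steps most likely to fail

1. Step 16 (bears the label). What may go wrong: intermolecular aldol oligomerisation or protodesilylation of the dienol ether outrunning the entropically and transannularly disfavoured ten-membered closure, or loss of facial control if the chelate does not form. Fallback (known chemistry, a samarium Reformatsky ring closure): it sets out from 27. NBS in THF at −78 °C should brominate the dienol ether regiospecifically at C2 to give the bromomethyl ketone F1. Slow addition of F1 to SmI2 in THF at −78 °C under high dilution should generate the samarium enolate, which adds to the C1 aldehyde held by O10 chelation. The fallback comes back to the route at 28.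

2. Step 10. What may go wrong: insufficient discrimination between the two faces of C7 by the C8 stereocentre, or leakage to the anti adduct through E/Z equilibration of the allylindium species. Fallback (allylboration with a geometrically fixed reagent): it sets out from 11. Acetylation (Ac2O, pyridine, DMAP) gives the acetate F2, and SN2′ borylation (B2pin2, Pd2(dba)3 cat., toluene, 50 °C) gives the allylboronate F3 with C8 cis to the borylmethyl group. F3 and 16 in toluene at 80 °C should react through a tight closed chair transition state, in which the short B–O and B–C bonds amplify the 1,3-allylic-strain bias and the geometry cannot scramble. This gives hydroxy ester 17 after work-up, and PPTS brings the sequence back to the route at 18.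

3. Step 17. What may go wrong: capture of the benzylic oxocarbenium ion by the neighbouring C1 hydroxyl in competition with water, which would stop the deprotection at a cyclic acetal or lead on to over-oxidation. Fallback (two-stage deprotection through that acetal): it sets out from 28. DDQ under anhydrous conditions (4 Å molecular sieves, CH2Cl2, 0 °C) should convert the PMB ether into the 1,10-O-(4-methoxybenzylidene) acetal F4, which 80% aqueous AcOH at room temperature should hydrolyse. The fallback comes back to the route at 29.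

Further compounds
F1 | step 16 | (1R,3S)-1-[(2S,3R)-2-[(1Z)-4-bromo-2-methyl-3-oxobut-1-en-1-yl]-4-methylidene-5-oxooxolan-3-yl]-3-[(4-methoxyphenyl)methoxy]-3-methyl-4-oxobutyl (2Z)-2-methylbut-2-enoate | BrCC(=O)/C(C)=C\[C@@H]1OC(=O)C(=C)[C@@H]1[C@H](OC(=O)/C(C)=C\C)C[C@](C)(OCc2ccc(OC)cc2)C=O
F2 | step 10 | methyl (4R,6S)-3-acetoxy-6-[(4-methoxyphenyl)methoxy]-6-methyl-2-methylidene-4-(triethylsilyloxy)oct-7-enoate (both C3 epimers) | C=C(C(=O)OC)C(OC(C)=O)[C@H](O[Si](CC)(CC)CC)C[C@](C)(OCc1ccc(OC)cc1)C=C
F3 | step 10 | methyl (2E,4R,6S)-6-[(4-methoxyphenyl)methoxy]-6-methyl-2-[(4,4,5,5-tetramethyl-1,3,2-dioxaborolan-2-yl)methyl]-4-(triethylsilyloxy)octa-2,7-dienoate | COC(=O)/C(CB1OC(C)(C)C(C)(C)O1)=C/[C@H](O[Si](CC)(CC)CC)C[C@](C)(OCc1ccc(OC)cc1)C=C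
F4 | step 17 | 1,10-O-(4-methoxybenzylidene) acetal of 29 (2-aryl-1,3-dioxolane across O1 and O10, both acetal epimers) | C=C1C(=O)O[C@H]2/C=C(/C)C(=O)C[C@@H]3OC(c4ccc(OC)cc4)O[C@@]3(C)C[C@@H](OC(=O)/C(C)=C\C)[C@@H]12
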